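**Retrosynthetic overview**
- The phenol is unmasked last from its methyl ether, and the oxazole C4–Cl is put in just before that by electrophilic chlorination.
- Key disconnection: oxazole bonds O1–C5 and C2–N3. They trace back to a 4-aryl NH-1,2,3-triazole and a trichloropyrrole acid chloride, joined with loss of dinitrogen.
- Feature on which this rests: oxazole C5 carries the para-oxygenated benzene ring, which can stabilise a vinyl cation at C5, and the O1–C2–N3 atoms are the carbonyl and acylated nitrogen of a 3,4,5-trichloropyrrole-2-carboxylic acid derivative.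
- The triazole comes from 4-ethynylanisole and azidotrimethylsilane; the acid chloride comes from 2-(trichloroacetyl)pyrrole by ring perchlorination, haloform hydrolysis and oxalyl chloride.
- Ring order: the benzene and pyrrole rings are bought, the triazole ring is built first, and the oxazole ring is then made from it.

Key step: step 5

Remark: the pyrrole N–H is carried unprotected throughout, on the assumption that three ring chlorines and the C2 carbonyl or oxazolyl group make it acidic but non-nucleophilic; the triazole is drawn as its 1H tautomer.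

**Step 1**
Reactants: 1 4-ethynylanisole; 2 azidotrimethylsilane
Product: 3 4-(4-methoxyphenyl)-1H-1,2,3-triazole
Conditions: CuI (5 mol %), DMF/MeOH 9:1, 100 °C, sealed vessel
Reagents that add atoms: none
Why: Copper-catalysed azide–alkyne cycloaddition; methanolysis of 2 releases hydrazoic acid in the flask, which adds to the copper acetylide of 1 and should give the N-unsubstituted 4-aryl triazole directly.

**Step 2**
Reactants: 4 2-(trichloroacetyl)pyrrole
Product: 7 2,2,2-trichloro-1-(3,4,5-trichloro-1H-pyrrol-2-yl)ethanone, via 4-chloro ketone 5 (not isolated), via 4,5-dichloro ketone 6 (not isolated)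
Conditions: SO2Cl2 (3.5 equiv), AcOH, 20 °C then 60 °C
Reagents that add atoms: sulfuryl chloride, O=S(=O)(Cl)Cl
Why: Electrophilic aromatic chlorination; the acylpyrrole should be chlorinated at C4, then C5, and last at C3 next to the acyl group, which is why excess reagent and warming are used, and the trichloroacetyl group is inert under these conditions.

**Step 3**
Reactants: 7 2,2,2-trichloro-1-(3,4,5-trichloro-1H-pyrrol-2-yl)ethanone
Product: 8 3,4,5-trichloro-1H-pyrrole-2-carboxylic acid
Conditions: NaOH (2 M aq, 3 equiv), THF, 0 °C to rt; then HCl to pH 2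
Reagents that add atoms: sodium hydroxide, [Na+].[OH-]
Why: Haloform-type cleavage; hydroxide attacks the trichloromethyl ketone carbonyl and trichloromethanide leaves as chloroform, while the ring chlorines of the pyrrolide are not displaced at room temperature.

**Step 4**
Reactants: 8 3,4,5-trichloro-1H-pyrrole-2-carboxylic acid
Product: 9 3,4,5-trichloro-1H-pyrrole-2-carbonyl chloride
Conditions: (COCl)2 (1.5 equiv), DMF (cat.), CH2Cl2, 0 °C to rt; evaporate, use crude at once
Reagents that add atoms: oxalyl chloride, O=C(Cl)C(=O)Cl
Why: Acid chloride formation through the chloroiminium salt from DMF and oxalyl chloride; the base-free conditions should keep the N–H acid chloride from condensing with itself.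

**Step 5**
Reactants: 3 4-(4-methoxyphenyl)-1H-1,2,3-triazole; 9 3,4,5-trichloro-1H-pyrrole-2-carbonyl chloride
Product: 12 5-(4-methoxyphenyl)-2-(3,4,5-trichloro-1H-pyrrol-2-yl)-1,3-oxazole, via 2-acyl triazole 10 (not isolated), via 1-acyl triazole 11 (not isolated)
Conditions: Et3N (1.1 equiv), ClCH2CH2Cl, 0 °C to rt, slow addition of 9; then TfOH (30 mol %), 80 °C
Reagents that add atoms: none
Why: The triazolide of 3 is N-acylated by 9, which forms the C2–N3 bond of the future oxazole, and should give mainly the 2-acyl isomer 10, which equilibrates by acyl transfer with the 1-acyl isomer 11 carrying the acyl group on the nitrogen next to the ring CH. Protonated 11 opens between N1 and N2 to a β-acylamino vinyl diazonium ion, which loses dinitrogen to a linear vinyl cation on the carbon bearing the p-anisyl group; the proton is given back when the oxazole forms, so the acid is only a promoter. The carbonyl oxygen, which the preferred amide rotamer holds next to the cation, then closes O1–C5 by a 5-endo attack on the in-plane vacant orbital; this is the known acid-mediated denitrogenative ring transformation of N-acyl 4-aryl-NH-1,2,3-triazoles into 2-substituted 5-aryloxazoles. No stereocenter is formed. The step needs the 5-aryl and not the 4-aryl oxazole, and the substrate secures it because dinitrogen can only leave from the isomer that places the charge on the anisyl-bearing carbon, where the p-methoxy group stabilises it, whereas the isomer acylated next to that carbon would need an unstabilised primary vinyl cation and should only revert. Slow addition of 9 to the triazolide should keep the acidic pyrrole N–H of 9 from self-acylation.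

**Step 6**
Reactants: 12 5-(4-methoxyphenyl)-2-(3,4,5-trichloro-1H-pyrrol-2-yl)-1,3-oxazole
Product: 13 4-chloro-5-(4-methoxyphenyl)-2-(3,4,5-trichloro-1H-pyrrol-2-yl)-1,3-oxazole
Conditions: NCS (1.05 equiv), DMF, rt to 40 °C
Reagents that add atoms: N-chlorosuccinimide, O=C1CCC(=O)N1Cl
Why: Electrophilic aromatic chlorination; C4 is the β-carbon of the enol ether O1–C5=C4 and is further activated through the conjugated p-methoxyphenyl group, so it should react before the anisole ortho carbons, and the pyrrole has no free carbon left.

**Step 7**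
Reactants: 13 4-chloro-5-(4-methoxyphenyl)-2-(3,4,5-trichloro-1H-pyrrol-2-yl)-1,3-oxazole
Product: 14 4-[4-chloro-2-(3,4,5-trichloro-1H-pyrrol-2-yl)-1,3-oxazol-5-yl]phenol
Conditions: BBr3 (4 equiv), CH2Cl2, −78 °C to rt; aqueous work-up
Reagents that add atoms: none
Why: Lewis-acid cleavage of an aryl methyl ether, in which bromide attacks the O-methyl group of the boron complex; the chloro-heteroarenes, the oxazole and the pyrrole N–H should tolerate BBr3.

**Compound list**
1 | 4-ethynylanisole | COc1ccc(C#C)cc1 | starting material
2 | azidotrimethylsilane | C[Si](C)(C)N=[N+]=[N-] | starting material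
3 | 4-(4-methoxyphenyl)-1H-1,2,3-triazole | COc1ccc(cc1)-c1c[nH]nn1 | intermediate
4 | 2-(trichloroacetyl)pyrrole, i.e. 2,2,2-trichloro-1-(1H-pyrrol-2-yl)ethanone | O=C(c1ccc[nH]1)C(Cl)(Cl)Cl | starting material
5 | 2,2,2-trichloro-1-(4-chloro-1H-pyrrol-2-yl)ethanone | O=C(c1cc(Cl)c[nH]1)C(Cl)(Cl)Cl | intermediate (not isolated)
6 | 2,2,2-trichloro-1-(4,5-dichloro-1H-pyrrol-2-yl)ethanone | O=C(c1cc(Cl)c(Cl)[nH]1)C(Cl)(Cl)Cl | intermediate (not isolated)
7 | 2,2,2-trichloro-1-(3,4,5-trichloro-1H-pyrrol-2-yl)ethanone | O=C(c1[nH]c(Cl)c(Cl)c1Cl)C(Cl)(Cl)Cl | intermediate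
8 | 3,4,5-trichloro-1H-pyrrole-2-carboxylic acid | OC(=O)c1[nH]c(Cl)c(Cl)c1Cl | intermediate
9 | 3,4,5-trichloro-1H-pyrrole-2-carbonyl chloride | O=C(Cl)c1[nH]c(Cl)c(Cl)c1Cl | intermediate
10 | [4-(4-methoxyphenyl)-2H-1,2,3-triazol-2-yl](3,4,5-trichloro-1H-pyrrol-2-yl)methanone | COc1ccc(cc1)-c1cnn(n1)C(=O)c1[nH]c(Cl)c(Cl)c1Cl | intermediate (not isolated)
11 | [4-(4-methoxyphenyl)-1H-1,2,3-triazol-1-yl](3,4,5-trichloro-1H-pyrrol-2-yl)methanone | COc1ccc(cc1)-c1cn(nn1)C(=O)c1[nH]c(Cl)c(Cl)c1Cl | intermediate (not isolated)
12 | 5-(4-methoxyphenyl)-2-(3,4,5-trichloro-1H-pyrrol-2-yl)-1,3-oxazole | COc1ccc(cc1)-c1cnc(o1)-c1[nH]c(Cl)c(Cl)c1Cl | intermediate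
13 | 4-chloro-5-(4-methoxyphenyl)-2-(3,4,5-trichloro-1H-pyrrol-2-yl)-1,3-oxazole | COc1ccc(cc1)-c1oc(nc1Cl)-c1[nH]c(Cl)c(Cl)c1Cl | intermediate
14 | 4-[4-chloro-2-(3,4,5-trichloro-1H-pyrrol-2-yl)-1,3-oxazol-5-yl]phenol | Oc1ccc(cc1)-c1oc(nc1Cl)-c1[nH]c(Cl)c(Cl)c1Cl | target

**Step count**
Total: 7 steps. Longest linear sequence: 6 steps (4 → 7 → 8 → 9 → 12 → 13 → 14).

**Steps most likely to fail**

1. Step 5. Three processes could divert it: self-acylation of the N–H acid chloride under base before it meets the triazolide; acyl transfer from the N-acyl triazole to stray nucleophiles in place of ring opening; and capture of the vinyl cation by chloride or by the pyrrole nitrogen instead of the amide oxygen. The fallback sets out from 7 and comes back at 12. Ketone 7 should acylate purchased 2-amino-1-(4-methoxyphenyl)ethanone hydrochloride (COc1ccc(cc1)C(=O)CN.Cl) with Et3N in MeCN by haloform-type aminolysis, giving the keto amide 3,4,5-trichloro-N-[2-(4-methoxyphenyl)-2-oxoethyl]-1H-pyrrole-2-carboxamide F1. Robinson–Gabriel cyclodehydration of the keto amide with POCl3 at 90 °C should then close the same oxazole 12 with no acid chloride and no diazonium chemistry.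

2. Step 2. The third chlorination, at C3 beside the strongly deactivating trichloroacetyl group, may stall, and forcing it may over-chlorinate the ring to non-aromatic material. The fallback sets out from 6, isolated after only 2 equiv of SO2Cl2, and comes back at 8. Methanolysis of 6 with NaOMe in MeOH should give methyl 4,5-dichloro-1H-pyrrole-2-carboxylate F2, whose single free position now sits beside a much weaker acceptor. Chlorination with NCS in DMF at 50 °C should then give methyl 3,4,5-trichloro-1H-pyrrole-2-carboxylate F3, and saponification with LiOH in THF/water followed by acidification returns acid 8.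

3. Step 6. Chlorination may also occur ortho to the methoxy group on the benzene ring, or a slight excess of NCS may over-chlorinate. The fallback sets out from 12 and comes back at 14, with the order of the last steps reversed so that the arene is deactivated during chlorination. BBr3 demethylation of 12 should give 4-[2-(3,4,5-trichloro-1H-pyrrol-2-yl)-1,3-oxazol-5-yl]phenol F4. Acetylation with Ac2O and pyridine in CH2Cl2 at 0 °C should give 4-[2-(3,4,5-trichloro-1H-pyrrol-2-yl)-1,3-oxazol-5-yl]phenyl acetate F5, in which the aryl ring is far less nucleophilic while oxazole C4 is still activated by the ring oxygen. NCS in DMF should then give 4-[4-chloro-2-(3,4,5-trichloro-1H-pyrrol-2-yl)-1,3-oxazol-5-yl]phenyl acetate F6, and K2CO3 in MeOH at rt should remove the acetate to give 14.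

**Further compounds**
F1 | step 5 | 3,4,5-trichloro-N-[2-(4-methoxyphenyl)-2-oxoethyl]-1H-pyrrole-2-carboxamide | COc1ccc(cc1)C(=O)CNC(=O)c1[nH]c(Cl)c(Cl)c1Cl
F2 | step 2 | methyl 4,5-dichloro-1H-pyrrole-2-carboxylate | COC(=O)c1cc(Cl)c(Cl)[nH]1
F3 | step 2 | methyl 3,4,5-trichloro-1H-pyrrole-2-carboxylate | COC(=O)c1[nH]c(Cl)c(Cl)c1Cl
F4 | step 6 | 4-[2-(3,4,5-trichloro-1H-pyrrol-2-yl)-1,3-oxazol-5-yl]phenol | Oc1ccc(cc1)-c1cnc(o1)-c1[nH]c(Cl)c(Cl)c1Cl
F5 | step 6 | 4-[2-(3,4,5-trichloro-1H-pyrrol-2-yl)-1,3-oxazol-5-yl]phenyl acetate | CC(=O)Oc1ccc(cc1)-c1cnc(o1)-c1[nH]c(Cl)c(Cl)c1Cl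
F6 | step 6 | 4-[4-chloro-2-(3,4,5-trichloro-1H-pyrrol-2-yl)-1,3-oxazol-5-yl]phenyl acetate | CC(=O)Oc1ccc(cc1)-c1oc(nc1Cl)-c1[nH]c(Cl)c(Cl)c1Cl
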